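Everything rests on cutting the C9–C10 bond of ring B: a C7 ketone two bonds from the ring-fusion carbon C5, with C9 joined to the quaternary, methyl-bearing C10, is the signature of an anionic oxy-Cope rearrangement of a 7-alkenylbicyclo[2.2.2]octenol. In a single operation the C7 alkoxide closes ring B, forges the C10 quaternary centre together with C9, and releases the C7 ketone as its enolate. The precursor is a tricyclic carbinol assembled from 2-methoxy-4-methylphenol by oxidative ketalisation and intramolecular Diels–Alder reaction: its C6 ketal is tied through oxygen to C18, C19 is a benzyl ether, and C7 carries the complete C8–C15 chain as a (Z)-alkenyl group.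

Key step: step 8

Remarks on the chemistry (assumptions, one line each):
- Numbering: labdane numbers are used for every ring compound, also for the bicyclic ones (C7 carbonyl or carbinol, C6 ketal, C2 and C5 bridgeheads, C1=C10 alkene with C20 on C10, C4 bearing C18 and C19).
- Alkene geometry: for C11 to end β at C9 (syn to C20) the C8=C9 unit of the precursor must be Z (C7 and C11 on the same side), because in the enforced boat array the C9 substituent cis to C7 is the one that ends syn to the C10 methyl; an E unit would give the C9 epimer, so the alkenyl donor is made as a (Z)-2-iodo-2-alkene.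
- Protecting groups: C19 is carried as a benzyl ether and C15 as a TBS ether, so that no aryl silane meets the dissolving metal and C19–OH is released in the operation that corrects the ring fusion.
- Resolution: it is assumed that the enantiomer of 5 with the configuration drawn for 6 is identified after separation (for example by anomalous-dispersion X-ray analysis).
- C8 is drawn throughout as the 8α-methyl epimer; it is epimerisable next to C7 and is fixed by equilibration in step 14.

Step 1
Reactants: 1 2-methylenepropane-1,3-diol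
Product: 2 2-[(benzyloxy)methyl]prop-2-en-1-ol
Conditions: BnBr, Ag2O, CH2Cl2, rt (diol in slight excess)
Reagents that add atoms: benzyl bromide, BrCc1ccccc1
Why: Silver(I) oxide-mediated Williamson etherification of a symmetrical diol should stop at the monoether, since the silver-coordinated diol is alkylated faster than the monoether formed, and no stereocentre arises.

Step 2
Reactants: 3 2-methoxy-4-methylphenol; 2 2-[(benzyloxy)methyl]prop-2-en-1-ol (about 3 equiv, excess recovered)
Product: 5 racemic 3-[(benzyloxy)methyl]-6-methoxy-8-methyl-5-oxatricyclo[4.3.1.0(3,7)]dec-8-en-10-one, via masked o-benzoquinone 4 (not isolated)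
Conditions: PhI(OAc)2, CH2Cl2, 0 °C to reflux
Reagents that add atoms: none
Why: Hypervalent-iodine oxidative dearomatisation in the presence of the allylic alcohol gives the mixed quinone monoketal, which is trapped by intramolecular Diels–Alder reaction before it can dimerise; the three-atom O–CH2 tether fixes the regiochemistry and the relative configuration of C2, C4, C5 and C6 (tethered arm C18 syn to the ketal bridge, CH2OBn arm C19 syn to the new C1=C10 bridge), so one racemic diastereomer should form.

Step 3
Reactants: 5 racemic tricyclic keto ketal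
Product: 6 3-[(benzyloxy)methyl]-6-methoxy-8-methyl-5-oxatricyclo[4.3.1.0(3,7)]dec-8-en-10-one as the single enantiomer drawn
Conditions: preparative HPLC on amylose tris(3,5-dimethylphenylcarbamate), hexane/i-PrOH
Reagents that add atoms: none
Why: Resolution by chromatography on a chiral stationary phase should separate the enantiomers of this rigid, UV-active ketone without chemical change, and it supplies the absolute configuration of C4 and C10 of the target.

Step 4
Reactants: 7 geraniol
Product: 8 tert-butyl{[(2E)-3,7-dimethylocta-2,6-dien-1-yl]oxy}dimethylsilane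
Conditions: TBSCl, imidazole, DMF, rt
Reagents that add atoms: tert-butyldimethylsilyl chloride, CC(C)(C)[Si](C)(C)Cl
Why: Imidazole-promoted silylation of a primary allylic alcohol is routine and gives an ether that tolerates organolithium, potassium hydride, samarium and dissolving-metal conditions.

Step 5
Reactants: 8 geranyl TBS ether
Product: 10 (4E)-6-{[tert-butyl(dimethyl)silyl]oxy}-4-methylhex-4-enal, via epoxide 9 (not isolated)
Conditions: mCPBA, CH2Cl2, −20 to 0 °C; then H5IO6, THF/H2O, 0 °C
Reagents that add atoms: 3-chloroperbenzoic acid, O=C(OO)c1cccc(Cl)c1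
Why: Prilezhaev epoxidation should prefer the more electron-rich distal C6=C7 bond over the allylically oxygenated C2=C3 bond, and periodic acid opens and cleaves the crude epoxide (glycol-type cleavage) to the aldehyde with loss of acetone while the 2E alkene is kept.

Step 6
Reactants: 10 aldehyde; 11 ethyltriphenylphosphonium iodide
Product: 12 tert-butyl{[(2E,6Z)-7-iodo-3-methylocta-2,6-dien-1-yl]oxy}dimethylsilane
Conditions: 11, n-BuLi, THF, 0 °C; I2, −78 °C; NaHMDS, −20 °C; then 10, −78 °C to rt
Reagents that add atoms: iodine, II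
Why: Wittig olefination with the α-iodo ylide Ph3P=C(I)CH3 (Stork–Zhao-type) is kinetically Z-selective for 2-iodo-2-alkenes, which places iodine cis to the chain as the rearrangement demands.

Step 7
Reactants: 12 (Z)-vinyl iodide; 6 resolved tricyclic ketone
Product: 14 tricyclic carbinol 3-[(benzyloxy)methyl]-10-[(2Z,6E)-8-{[tert-butyl(dimethyl)silyl]oxy}-6-methylocta-2,6-dien-2-yl]-6-methoxy-8-methyl-5-oxatricyclo[4.3.1.0(3,7)]dec-8-en-10-ol with the alkenyl group syn to C1=C10, via alkenyllithium 13 (not isolated)
Conditions: t-BuLi (2 equiv), Et2O, −78 °C; then 6, THF, −78 to −20 °C; NH4Cl (aq)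
Reagents that add atoms: none
Why: Iodine–lithium exchange retains the Z geometry and the alkenyllithium should add (1,2-addition) to the non-enolisable C7 ketone from the face of the C1=C10 bridge, which is less shielded than the face under the C3 methylene, so the new C7 stereocentre carries the alkenyl group syn to C1=C10.

Step 8
Reactants: 14 tricyclic carbinol
Product: 17 19-benzyloxy-15-(tert-butyldimethylsilyloxy)-6α,18-epoxy-6β-methoxy-5β-H-labda-1,13E-dien-7-one (cis-fused), via potassium alkoxide 15 (not isolated), via potassium enolate 16 (not isolated)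
Conditions: KH, 18-crown-6, THF, 0 °C to reflux; then NH4Cl (aq), −78 °C
Reagents that add atoms: none
Why: KH with 18-crown-6 turns 14 into the weakly ion-paired C7 alkoxide 15, which undergoes a concerted suprafacial [3,3] shift across C9=C8–C7–C2–C1=C10, breaking C7–C2 and forming C9–C10 to give enolate 16, protonated on quench to 17. The closest known reaction is the anionic oxy-Cope rearrangement of 2-alkenylbicyclo[2.2.2]oct-5-en-2-ols derived from masked o-benzoquinone Diels–Alder adducts, which gives cis-fused decalenones. Ring B (C5–C6–C7–C8–C9–C10) is closed by the new C9–C10 σ-bond inside a six-centre boat transition state imposed by the bicycle, that is by sigmatropic reorganisation and not by an ionic exo or endo cyclisation. C10 is fixed because C9 can only reach the face of C1=C10 turned towards the C6–C7 bridge, which puts the C10 methyl cis to H5 and syn to the untethered arm C19; C9 follows from the Z geometry, since in the boat the C9 substituent cis to C7 (C11) ends on the same face of ring B as the C10 methyl; C8 is set on protonation of 16 and stays epimerisable. The step needs the [3,3] path to win over retro-addition or fragmentation of the alkoxide, which the syn placement of the alkenyl group from step 7 and the rigid, pre-organised 1,5-diene should secure.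

Step 9
Reactants: 17 cis-fused keto ketal
Product: 18 19-benzyloxy-15-(tert-butyldimethylsilyloxy)-18-hydroxy-5β-H-labda-1,13E-dien-7-one
Conditions: SmI2 (5 equiv), THF/MeOH, −78 °C to rt
Reagents that add atoms: none
Why: Samarium diiodide reduction of an α-alkoxy ketone: the C7 ketyl expels first one and then the other C6 oxygen substituent, each time followed by protonation of the samarium enolate, which turns C6 into CH2, opens the oxolane to free C18–OH and leaves the ethers, both alkenes and the ring-fusion centres untouched.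

Step 10
Reactants: 18 hydroxy ketone
Product: 19 19-benzyloxy-15-(tert-butyldimethylsilyloxy)-18-hydroxy-5β-H-labd-13E-en-7-one
Conditions: H2 (1 atm), RhCl(PPh3)3 (cat.), benzene/EtOH, rt
Reagents that add atoms: none
Why: Homogeneous hydrogenation with Wilkinson's catalyst should saturate the cis-disubstituted ring alkene C1=C2 much faster than the trisubstituted, allylically oxygenated C13=C14 bond and does not hydrogenolyse the benzyl ether; no stereocentre is created.

Step 11
Reactants: 19 saturated hydroxy ketone
Product: 20 19-benzyloxy-15-(tert-butyldimethylsilyloxy)-18-iodo-5β-H-labd-13E-en-7-one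
Conditions: PPh3, I2, imidazole, toluene, 80 °C
Reagents that add atoms: iodine, II
Why: Appel-type iodination under Garegg–Samuelsson conditions converts the only free hydroxyl into the iodide; the neopentyl position needs heat but cannot eliminate because C4 bears no hydrogen, and the imidazole buffer protects the silyl ether.

Step 12
Reactants: 20 neopentyl iodide
Product: 21 19-benzyloxy-15-(tert-butyldimethylsilyloxy)-5β-H-labd-13E-en-7-one
Conditions: Bu3SnH, AIBN (cat.), toluene, 80 °C
Reagents that add atoms: none
Why: Radical chain dehalogenation with tributyltin hydride turns C18 into the methyl group; the primary C18 radical has no favourable cyclisation onto C13=C14 or the ketone and is quenched by the tin hydride.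

Step 13
Reactants: 21 cis-fused ketone
Product: 23 19-benzyloxy-15-(tert-butyldimethylsilyloxy)labda-5,13E-dien-7-one, via silyl enol ether 22 (not isolated)
Conditions: LDA, THF, −78 °C, then TMSCl; solvent exchange; Pd(OAc)2, MeCN, rt
Reagents that add atoms: none
Why: Saegusa–Ito oxidation: kinetic deprotonation should occur at the C6 methylene in preference to the C8 methine, and palladium(II) converts the Δ6 silyl enol ether by β-hydride elimination of H5 into the C5=C6 enone, which erases the cis ring-fusion centre.

Step 14
Reactants: 23 enone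
Product: 25 15-(tert-butyldimethylsilyloxy)-19-hydroxylabd-13E-en-7-one (5α-H, 8α-methyl, 9β side chain), via lithium enolate 24 (not isolated)
Conditions: Li, NH3(l)/THF, −78 °C; solid NH4Cl; then NaOMe (cat.), MeOH, rt
Reagents that add atoms: none
Why: Dissolving-metal (Birch-type) reduction of the enone should deliver the new H5 axially on the α face, opposite the axial C20 and C19 groups, to give the trans ring fusion as the lithium enolate (which shields C7 from further reduction), while the same medium cleaves the C19 benzyl ether; methoxide then equilibrates C8 to the equatorial 8α-methyl epimer, which avoids a 1,3-diaxial contact with C20.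

Step 15
Reactants: 25 trans-fused hydroxy ketone
Product: 26 19-acetoxy-15-(tert-butyldimethylsilyloxy)labd-13E-en-7-one
Conditions: Ac2O, pyridine, DMAP (cat.), CH2Cl2, rt
Reagents that add atoms: acetic anhydride, CC(=O)OC(C)=O
Why: DMAP-catalysed acylation esterifies the only free hydroxyl, the hindered neopentyl C19–OH, while C15 is still silylated.

Step 16
Reactants: 26 acetate silyl ether
Product: 27 19-acetoxy-15-hydroxylabd-13E-en-7-one, (4S,5R,8S,9S,10R), the target
Conditions: HF·pyridine, THF/pyridine, 0 °C to rt
Reagents that add atoms: none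
Why: Fluoride-mediated desilylation under buffered conditions removes the primary allylic TBS group without touching the acetate, the ketone or the C8 centre.

Compound list
1 | 2-methylenepropane-1,3-diol | C=C(CO)CO | starting material
2 | 2-[(benzyloxy)methyl]prop-2-en-1-ol | C=C(CO)COCc1ccccc1 | intermediate
3 | 2-methoxy-4-methylphenol | COc1cc(C)ccc1O | starting material
4 | 6-({2-[(benzyloxy)methyl]prop-2-en-1-yl}oxy)-6-methoxy-4-methylcyclohexa-2,4-dien-1-one (masked o-benzoquinone, racemic) | COC1(OCC(=C)COCc2ccccc2)C=C(C)C=CC1=O | intermediate (not isolated)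
5 | racemic 3-[(benzyloxy)methyl]-6-methoxy-8-methyl-5-oxatricyclo[4.3.1.0(3,7)]dec-8-en-10-one (both enantiomers shown) | c5ccccc5COC[C@@]1(CO3)C[C@H]4C=C(C)[C@@H]1[C@]3(OC)C4=O.c5ccccc5COC[C@]1(CO3)C[C@@H]4C=C(C)[C@H]1[C@@]3(OC)C4=O | intermediate
6 | the same tricyclic keto ketal, single enantiomer (C19 arm syn to C1=C10, C18 in the oxolane) | c5ccccc5COC[C@@]1(CO3)C[C@H]4C=C(C)[C@@H]1[C@]3(OC)C4=O | intermediate
7 | geraniol | CC(C)=CCC/C(C)=C/CO | starting material
8 | tert-butyl{[(2E)-3,7-dimethylocta-2,6-dien-1-yl]oxy}dimethylsilane | CC(C)=CCC/C(C)=C/CO[Si](C)(C)C(C)(C)C | intermediate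
9 | 6,7-epoxide of 8 (racemic) | CC1(C)OC1CC/C(C)=C/CO[Si](C)(C)C(C)(C)C | intermediate (not isolated)
10 | (4E)-6-{[tert-butyl(dimethyl)silyl]oxy}-4-methylhex-4-enal | O=CCC/C(C)=C/CO[Si](C)(C)C(C)(C)C | intermediate
11 | ethyltriphenylphosphonium iodide | CC[P+](c1ccccc1)(c1ccccc1)c1ccccc1.[I-] | starting material
12 | tert-butyl{[(2E,6Z)-7-iodo-3-methylocta-2,6-dien-1-yl]oxy}dimethylsilane | C/C(I)=C/CC/C(C)=C/CO[Si](C)(C)C(C)(C)C | intermediate
13 | (2E,6E)-8-(tert-butyldimethylsilyloxy)-6-methylocta-2,6-dien-2-yllithium | C/C([Li])=C/CC/C(C)=C/CO[Si](C)(C)C(C)(C)C | intermediate (not isolated)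
14 | tricyclic carbinol: C7 tertiary alcohol bearing the (Z)-alkenyl chain syn to C1=C10, C6 ketal tied to C18, C19 benzyl ether | c5ccccc5COC[C@@]1(CO3)C[C@H]4C=C(C)[C@@H]1[C@]3(OC)[C@]4(O)/C(C)=C\CC/C(C)=C/CO[Si](C)(C)C(C)(C)C | intermediate
15 | potassium C7 alkoxide of 14 | c5ccccc5COC[C@@]1(CO3)C[C@H]4C=C(C)[C@@H]1[C@]3(OC)[C@]4([O-])/C(C)=C\CC/C(C)=C/CO[Si](C)(C)C(C)(C)C.[K+] | intermediate (not isolated)
16 | potassium C7=C8 enolate of 17 | c4ccccc4COC[C@@]1(CO3)CC=C[C@]2(C)[C@@H](CC/C(C)=C/CO[Si](C)(C)C(C)(C)C)C(C)=C([O-])[C@@]3(OC)[C@H]12.[K+] | intermediate (not isolated)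
17 | 19-benzyloxy-15-(tert-butyldimethylsilyloxy)-6α,18-epoxy-6β-methoxy-5β-H-labda-1,13E-dien-7-one | c4ccccc4COC[C@@]1(CO3)CC=C[C@]2(C)[C@@H](CC/C(C)=C/CO[Si](C)(C)C(C)(C)C)[C@H](C)C(=O)[C@@]3(OC)[C@H]12 | intermediate
18 | 19-benzyloxy-15-(tert-butyldimethylsilyloxy)-18-hydroxy-5β-H-labda-1,13E-dien-7-one | c4ccccc4COC[C@@]1(CO)CC=C[C@]2(C)[C@@H](CC/C(C)=C/CO[Si](C)(C)C(C)(C)C)[C@H](C)C(=O)C[C@H]12 | intermediate
19 | 19-benzyloxy-15-(tert-butyldimethylsilyloxy)-18-hydroxy-5β-H-labd-13E-en-7-one | c4ccccc4COC[C@@]1(CO)CCC[C@]2(C)[C@@H](CC/C(C)=C/CO[Si](C)(C)C(C)(C)C)[C@H](C)C(=O)C[C@H]12 | intermediate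
20 | 19-benzyloxy-15-(tert-butyldimethylsilyloxy)-18-iodo-5β-H-labd-13E-en-7-one | c4ccccc4COC[C@@]1(CI)CCC[C@]2(C)[C@@H](CC/C(C)=C/CO[Si](C)(C)C(C)(C)C)[C@H](C)C(=O)C[C@H]12 | intermediate
21 | 19-benzyloxy-15-(tert-butyldimethylsilyloxy)-5β-H-labd-13E-en-7-one | c4ccccc4COC[C@@]1(C)CCC[C@]2(C)[C@@H](CC/C(C)=C/CO[Si](C)(C)C(C)(C)C)[C@H](C)C(=O)C[C@H]12 | intermediate
22 | 7-(trimethylsilyloxy)-Δ6 silyl enol ether of 21 | c4ccccc4COC[C@@]1(C)CCC[C@]2(C)[C@@H](CC/C(C)=C/CO[Si](C)(C)C(C)(C)C)[C@H](C)C(O[Si](C)(C)C)=C[C@H]12 | intermediate (not isolated)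
23 | 19-benzyloxy-15-(tert-butyldimethylsilyloxy)labda-5,13E-dien-7-one | c4ccccc4COC[C@@]1(C)CCC[C@]2(C)[C@@H](CC/C(C)=C/CO[Si](C)(C)C(C)(C)C)[C@H](C)C(=O)C=C12 | intermediate
24 | dilithium salt: Δ6 enolate and C19 alkoxide of 25 | [Li+].[Li+].[O-]C[C@@]1(C)CCC[C@]2(C)[C@@H](CC/C(C)=C/CO[Si](C)(C)C(C)(C)C)[C@H](C)C([O-])=C[C@@H]12 | intermediate (not isolated)
25 | 15-(tert-butyldimethylsilyloxy)-19-hydroxylabd-13E-en-7-one | OC[C@@]1(C)CCC[C@]2(C)[C@@H](CC/C(C)=C/CO[Si](C)(C)C(C)(C)C)[C@H](C)C(=O)C[C@@H]12 | intermediate
26 | 19-acetoxy-15-(tert-butyldimethylsilyloxy)labd-13E-en-7-one | CC(=O)OC[C@@]1(C)CCC[C@]2(C)[C@@H](CC/C(C)=C/CO[Si](C)(C)C(C)(C)C)[C@H](C)C(=O)C[C@@H]12 | intermediate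
27 | 19-acetoxy-15-hydroxylabd-13E-en-7-one, (4S,5R,8S,9S,10R) | CC(=O)OC[C@@]1(C)CCC[C@]2(C)[C@@H](CC/C(C)=C/CO)[C@H](C)C(=O)C[C@@H]12 | target

Total step count: 16. Longest linear sequence: 13 steps (steps 1–3 and 7–16, or equally steps 4–16).

Steps most likely to fail

Step 8. The rearrangement may stall, or the alkoxide may fragment, because the inward-pointing C11 chain of the Z-alkenyl group is pressed against the C6 methoxy group in the boat transition state. Fallback, setting out from 6 and returning at 18: the C6 oxygens are removed before the alkenyl group is introduced. Ketone 6 is reduced with SmI2 in THF/MeOH to the bicyclic hydroxy ketone F1 (C6 now CH2, C18–OH free). Its hydroxyl is capped with TMSCl/Et3N to give the silyl ether F2. CeCl3-promoted addition of 13 gives the adduct F3, which is desilylated on mild acidic work-up to the diol F4. KH/18-crown-6 then effects the same [3,3] shift, now with only a C6 hydrogen facing C11, and should deliver 18.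

Step 7. Addition of the hindered trisubstituted alkenyllithium may be slow or may occur from the wrong face, since the C6 methoxy group lies on the face of attack. Fallback, setting out from 10 and 6 and returning at 17: the C8 methyl group is left out of the nucleophile and introduced afterwards. Aldehyde 10 undergoes Stork–Zhao olefination with (iodomethyl)triphenylphosphonium iodide/NaHMDS to the (Z)-1-iodoalkene F5. t-BuLi converts it into the smaller alkenyllithium F6, which is added to 6 to give the carbinol F7. KH/18-crown-6 rearranges F7 to the potassium enolate F8, which is C-methylated at C8 with iodomethane in the same flask (C6 is fully substituted, so no second site competes) to give 17 after equilibration at C8.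

Step 14. The allylic C15 silyloxy group may be lost reductively, or C7 over-reduced, under the excess metal needed for debenzylation. Fallback, setting out from 23 and returning at 27: the allylic oxygen is unmasked first, so that it is present as an alkoxide that resists cleavage. Enone 23 is desilylated with HF·pyridine to the hydroxy enone F9 and reduced with Li/NH3 (then methoxide equilibration) to the 15,19-diol F10. Acetylation gives the diacetate F11, and the unhindered allylic C15 acetate is removed selectively (lipase-mediated hydrolysis, or K2CO3/MeOH at 0 °C) in preference to the neopentyl C19 acetate to give 27.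

Further compounds
F1 | step 8 | bicyclic hydroxy ketone from 6 (C6 CH2, C18–OH, C19 OBn) | c5ccccc5COC[C@@]1(CO)C[C@H]4C=C(C)[C@@H]1CC4=O
F2 | step 8 | C18 trimethylsilyl ether of F1 | c5ccccc5COC[C@@]1(CO[Si](C)(C)C)C[C@H]4C=C(C)[C@@H]1CC4=O
F3 | step 8 | C7 alkenyl carbinol from F2 (C18 OTMS) | c5ccccc5COC[C@@]1(CO[Si](C)(C)C)C[C@H]4C=C(C)[C@@H]1C[C@]4(O)/C(C)=C\CC/C(C)=C/CO[Si](C)(C)C(C)(C)C
F4 | step 8 | C7 alkenyl carbinol with free C18–OH | c5ccccc5COC[C@@]1(CO)C[C@H]4C=C(C)[C@@H]1C[C@]4(O)/C(C)=C\CC/C(C)=C/CO[Si](C)(C)C(C)(C)C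
F5 | step 7 | tert-butyl{[(2E,6Z)-7-iodo-3-methylhepta-2,6-dien-1-yl]oxy}dimethylsilane | I/C=C\CC/C(C)=C/CO[Si](C)(C)C(C)(C)C
F6 | step 7 | (1Z,5E)-7-(tert-butyldimethylsilyloxy)-5-methylhepta-1,5-dien-1-yllithium | [Li]/C=C\CC/C(C)=C/CO[Si](C)(C)C(C)(C)C
F7 | step 7 | tricyclic carbinol lacking the C8 methyl group | c5ccccc5COC[C@@]1(CO3)C[C@H]4C=C(C)[C@@H]1[C@]3(OC)[C@]4(O)/C=C\CC/C(C)=C/CO[Si](C)(C)C(C)(C)C
F8 | step 7 | potassium C7=C8 enolate lacking the C8 methyl group | c4ccccc4COC[C@@]1(CO3)CC=C[C@]2(C)[C@@H](CC/C(C)=C/CO[Si](C)(C)C(C)(C)C)C=C([O-])[C@@]3(OC)[C@H]12.[K+]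
F9 | step 14 | 19-benzyloxy-15-hydroxylabda-5,13E-dien-7-one | c4ccccc4COC[C@@]1(C)CCC[C@]2(C)[C@@H](CC/C(C)=C/CO)[C@H](C)C(=O)C=C12
F10 | step 14 | 15,19-dihydroxylabd-13E-en-7-one | OC[C@@]1(C)CCC[C@]2(C)[C@@H](CC/C(C)=C/CO)[C@H](C)C(=O)C[C@@H]12
F11 | step 14 | 15,19-diacetoxylabd-13E-en-7-one | CC(=O)OC[C@@]1(C)CCC[C@]2(C)[C@@H](CC/C(C)=C/COC(C)=O)[C@H](C)C(=O)C[C@@H]12
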